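**Retrosynthetic overview**
1. Target ⇒ acid deprotection of the protected dienone ⇒ Stille coupling of an α‑iodoenone core with an (R,E)‑vinylstannane. The stannane carbinol comes from catalytic reduction of an achiral ynone.
2. The cyclohexenone is the only ring that is built. It is closed by an intramolecular HWE reaction (C2=C3) of a β‑ketophosphonate, which is made from the C1 aldehyde with a diazophosphonate.
3. C1 aldehyde and C8 enoate ⇒ 2‑substituted succinaldehyde ⇒ iminium transfer hydrogenation (sets C6) of a 2‑substituted (Z)‑butenedial ⇒ ¹O₂ opening of a 3‑substituted furan.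
4. Furyl carbinol ⇒ L‑proline aldol of 2,2‑dimethyl‑1,3‑dioxan‑5‑one with furan‑3‑carbaldehyde (sets C4 and C5). The dioxane ring comes with the starting material.

Assumption: compounds 7, 10 and 14 are taken as catalogue chemicals. Atom labels follow the target ring: C1 = C=O, C2=C3 alkene, C4 and C5 carbinols, C6 carries the chain C7H2–C8H=C9(Me)CO2H.

**Step 1**
Reactants: 1 2,2‑dimethyl‑1,3‑dioxan‑5‑one; 2 furan‑3‑carbaldehyde
Product: 3 (4S)‑4‑[(S)‑furan‑3‑yl(hydroxy)methyl]‑2,2‑dimethyl‑1,3‑dioxan‑5‑one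
Conditions: L‑proline (30 mol %), DMF, 4 °C, 3–5 d
Reagents that add atoms: none
Why: Direct enamine aldol through a List–Houk chair transition state, in which the L‑proline enamine of 1 adds to the Re face of the acid‑activated, non‑enolisable aldehyde 2, giving the anti adduct and setting C4 and C5 under catalyst control.

**Step 2**
Reactants: 3 (4S)‑4‑[(S)‑furan‑3‑yl(hydroxy)methyl]‑2,2‑dimethyl‑1,3‑dioxan‑5‑one
Product: 4 (4S)‑4‑[(S)‑furan‑3‑yl(triethylsilyloxy)methyl]‑2,2‑dimethyl‑1,3‑dioxan‑5‑one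
Conditions: TESOTf, 2,6‑lutidine, CH2Cl2, −78 °C
Reagents that add atoms: triethylsilyl triflate, CC[Si](CC)(CC)OS(=O)(=O)C(F)(F)F
Why: O‑silylation blocks retro‑aldol cleavage and later hemiacetal or furan re‑formation, and no stereocentre is touched.

**Step 3**
Reactants: 4 (4S)‑4‑[(S)‑furan‑3‑yl(triethylsilyloxy)methyl]‑2,2‑dimethyl‑1,3‑dioxan‑5‑one
Product: 6 (Z)‑2‑{(S)‑[(4S)‑2,2‑dimethyl‑5‑oxo‑1,3‑dioxan‑4‑yl](triethylsilyloxy)methyl}but‑2‑enedial, via furan endoperoxide (5‑substituted 2,3,7‑trioxabicyclo[2.2.1]hept‑5‑ene, both facial isomers) 5 (not isolated)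
Conditions: O2, hν, tetraphenylporphyrin (cat.), CH2Cl2, −78 °C; then Me2S, −78 → 0 °C; used at once
Reagents that add atoms: dioxygen, O=O
Why: Furan photooxygenation ([4+2] with ¹O₂) followed by O–O reduction unmasks the furan as the cis‑enedial (C1 and C8 aldehydes) under neutral conditions, and the furan is the only ¹O₂‑reactive site.

**Step 4**
Reactants: 6 (Z)‑2‑{(S)‑[(4S)‑2,2‑dimethyl‑5‑oxo‑1,3‑dioxan‑4‑yl](triethylsilyloxy)methyl}but‑2‑enedial; 7 tert‑butyl 2‑(triphenyl‑λ5‑phosphanylidene)propanoate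
Product: 9 tert‑butyl (2E,5R,6S)‑6‑[(4S)‑2,2‑dimethyl‑5‑oxo‑1,3‑dioxan‑4‑yl]‑5‑formyl‑2‑methyl‑6‑(triethylsilyloxy)hex‑2‑enoate, via (2R)‑2‑{(S)‑[(4S)‑2,2‑dimethyl‑5‑oxo‑1,3‑dioxan‑4‑yl](triethylsilyloxy)methyl}butanedial 8 (not isolated)
Conditions: (S)‑2‑tert‑butyl‑3‑methylimidazolidin‑4‑one·TFA (20 mol %), Hantzsch ester (1.05 equiv), CHCl3, −30 °C; then 7 (1.0 equiv), −30 → 0 °C
Reagents that add atoms: none
Why: Proposed new method: the amine salt should condense selectively with the unhindered C8 aldehyde because the C1 aldehyde is α‑branched, which places C6 at the β‑position of the iminium ion, and the Hantzsch ester then delivers hydride to the face left open by the tert‑butyl group, so C6 (R) is created by C–H bond formation under catalyst control and not by enol protonation; iminium E/Z isomerisation is tolerated because this catalyst class is stereoconvergent, the other catalyst enantiomer is available if the facial sense is reversed, and the saturated dialdehyde is trapped in situ by the stabilised, α‑branched ylide, which reacts only with the unbranched C8 aldehyde (E‑selective Wittig); the closest known reaction is iminium‑catalysed transfer hydrogenation of β,β‑disubstituted enals, which has not been shown on ene‑dials or next to a silyloxy stereocentre.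

**Step 5**
Reactants: 9 tert‑butyl (2E,5R,6S)‑6‑[(4S)‑2,2‑dimethyl‑5‑oxo‑1,3‑dioxan‑4‑yl]‑5‑formyl‑2‑methyl‑6‑(triethylsilyloxy)hex‑2‑enoate; 10 dimethyl (diazomethyl)phosphonate
Product: 12 tert‑butyl (2E)‑4‑[(7R,8S,8aR)‑2,2‑dimethyl‑6‑oxo‑8‑(triethylsilyloxy)‑4,7,8,8a‑tetrahydro‑6H‑1,3‑benzodioxin‑7‑yl]‑2‑methylbut‑2‑enoate, via tert‑butyl (2E,5R)‑7‑(dimethoxyphosphoryl)‑5‑{(S)‑[(4S)‑2,2‑dimethyl‑5‑oxo‑1,3‑dioxan‑4‑yl](triethylsilyloxy)methyl}‑2‑methyl‑6‑oxohept‑2‑enoate 11 (not isolated)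
Conditions: SnCl2 (10 mol %), CH2Cl2, 0 °C → rt; solvent switch to toluene, K2CO3 (1.5 equiv), 18‑crown‑6, rt
Reagents that add atoms: none
Why: Holmquist–Roskamp homologation (diazo addition, 1,2‑H shift, loss of N2) turns the aldehyde into the β‑ketophosphonate without base, so C6 is untouched, and the doubly activated C2–H is then the only site K2CO3 deprotonates, so an intramolecular Horner–Wadsworth–Emmons reaction on the electrophilic dioxanone carbonyl closes the cyclohexenone; no new stereocentre forms, and C4 changes from S to R only through CIP ranking.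

**Step 6**
Reactants: 12 the bicyclic enone from step 5
Product: 13 tert‑butyl (2E)‑4‑[(7R,8S,8aR)‑5‑iodo‑2,2‑dimethyl‑6‑oxo‑8‑(triethylsilyloxy)‑4,7,8,8a‑tetrahydro‑6H‑1,3‑benzodioxin‑7‑yl]‑2‑methylbut‑2‑enoate
Conditions: I2 (0.6 equiv), PhI(OCOCF3)2 (0.6 equiv), pyridine, CH2Cl2, rt, dark
Reagents that add atoms: iodine, II
Why: Johnson‑type α‑iodination of an enone in its hypervalent‑iodine variant for β‑substituted enones; the trisubstituted enoate is too electron‑poor to compete, and pyridine is too weak a base to epimerise C6.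

**Step 7**
Reactants: 14 hept‑6‑yn‑2‑one
Product: 15 (2R)‑hept‑6‑yn‑2‑ol
Conditions: (R)‑selective alcohol dehydrogenase (Lactobacillus kefir type), NADP+ (cat.), i‑PrOH, phosphate buffer pH 7, 30 °C
Reagents that add atoms: none
Why: Biocatalytic anti‑Prelog ketone reduction distinguishes methyl from the alkyl chain and gives the (R)‑carbinol in >99 % ee.

**Step 8**
Reactants: 15 (2R)‑hept‑6‑yn‑2‑ol
Product: 16 (2R,6E)‑7‑(tributylstannyl)hept‑6‑en‑2‑ol
Conditions: Bu3SnH, Pd2(dba)3 (0.5 mol %), Cy3P·HBF4, i‑Pr2NEt, CH2Cl2, 0 °C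
Reagents that add atoms: tributyltin hydride, CCCC[SnH](CCCC)CCCC
Why: Pd‑catalysed syn‑hydrostannation in which the bulky phosphine places tin on the terminal carbon to give the (E)‑stannane, and the free alcohol is tolerated.

**Step 9**
Reactants: 13 the iodoenone from step 6; 16 (2R,6E)‑7‑(tributylstannyl)hept‑6‑en‑2‑ol
Product: 17 tert‑butyl (2E)‑4‑{(7R,8S,8aR)‑5‑[(1E,6R)‑6‑hydroxyhept‑1‑en‑1‑yl]‑2,2‑dimethyl‑6‑oxo‑8‑(triethylsilyloxy)‑4,7,8,8a‑tetrahydro‑6H‑1,3‑benzodioxin‑7‑yl}‑2‑methylbut‑2‑enoate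
Conditions: Pd2(dba)3 (5 mol %), AsPh3 (20 mol %), CuI (10 mol %), NMP, rt → 40 °C
Reagents that add atoms: none
Why: Stille coupling of an α‑iodoenone retains the alkene geometry and runs under base‑free conditions, which protects the β‑silyloxy ketone and C6.

**Step 10**
Reactants: 17 the protected dienone from step 9
Product: 18 pestallic acid I
Conditions: TFA/CH2Cl2/H2O (10:10:1), 0 °C → rt
Reagents that add atoms: none
Why: A single acidolysis removes the tert‑butyl ester, the acetonide and the TES ether, and no base is present, so C6 and the β‑hydroxy ketone are preserved.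

**Compound list**
1 | 2,2‑dimethyl‑1,3‑dioxan‑5‑one | CC1(C)OCC(=O)CO1 | starting material
2 | furan‑3‑carbaldehyde | O=Cc1ccoc1 | starting material
3 | (4S)‑4‑[(S)‑furan‑3‑yl(hydroxy)methyl]‑2,2‑dimethyl‑1,3‑dioxan‑5‑one | O=C1COC(C)(C)O[C@H]1[C@@H](O)c1ccoc1 | intermediate
4 | TES ether of 3 | O=C1COC(C)(C)O[C@H]1[C@@H](O[Si](CC)(CC)CC)c1ccoc1 | intermediate
5 | furan endoperoxide of 4 (facial isomers) | O=C1COC(C)(C)O[C@H]1[C@@H](O[Si](CC)(CC)CC)C1=CC2OOC1O2 | intermediate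
6 | (Z)‑2‑substituted but‑2‑enedial | O=C1COC(C)(C)O[C@H]1[C@@H](O[Si](CC)(CC)CC)/C(C=O)=C/C=O | intermediate
7 | tert‑butyl 2‑(triphenyl‑λ5‑phosphanylidene)propanoate | CC(C(=O)OC(C)(C)C)=P(c1ccccc1)(c1ccccc1)c1ccccc1 | starting material
8 | (2R)‑2‑substituted butanedial | O=C1COC(C)(C)O[C@H]1[C@@H](O[Si](CC)(CC)CC)[C@H](C=O)CC=O | intermediate
9 | C1 aldehyde with complete enoate chain | C/C(=C\C[C@@H](C=O)[C@H](O[Si](CC)(CC)CC)[C@@H]1OC(C)(C)OCC1=O)C(=O)OC(C)(C)C | intermediate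
10 | dimethyl (diazomethyl)phosphonate | COP(=O)(OC)C=[N+]=[N-] | starting material
11 | β‑ketophosphonate | C/C(=C\C[C@@H](C(=O)CP(=O)(OC)OC)[C@H](O[Si](CC)(CC)CC)[C@@H]1OC(C)(C)OCC1=O)C(=O)OC(C)(C)C | intermediate
12 | bicyclic enone | C/C(=C\C[C@H]1C(=O)C=C2COC(C)(C)O[C@H]2[C@H]1O[Si](CC)(CC)CC)C(=O)OC(C)(C)C | intermediate
13 | α‑iodoenone | C/C(=C\C[C@H]1C(=O)C(I)=C2COC(C)(C)O[C@H]2[C@H]1O[Si](CC)(CC)CC)C(=O)OC(C)(C)C | intermediate
14 | hept‑6‑yn‑2‑one | CC(=O)CCCC#C | starting material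
15 | (2R)‑hept‑6‑yn‑2‑ol | C[C@@H](O)CCCC#C | intermediate
16 | (2R,6E)‑7‑(tributylstannyl)hept‑6‑en‑2‑ol | C[C@@H](O)CCC/C=C/[Sn](CCCC)(CCCC)CCCC | intermediate
17 | protected pestallic acid I | C/C(=C\C[C@H]1C(=O)C(/C=C/CCC[C@@H](C)O)=C2COC(C)(C)O[C@H]2[C@H]1O[Si](CC)(CC)CC)C(=O)OC(C)(C)C | intermediate
18 | pestallic acid I | C/C(=C\C[C@H]1C(=O)C(/C=C/CCC[C@@H](C)O)=C(CO)[C@@H](O)[C@H]1O)C(=O)O | target

**Step count**
- Total steps: 10.
- Longest linear sequence: 8 (steps 1, 2, 3, 4, 5, 6, 9, 10).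

**Steps most likely to fail**

**Step 4 (the new step).** The risks are poor site selectivity between the two aldehydes, a mismatched influence of the C5 stereocentre, and epimerisation of 8. The fallback uses known chemistry, sets out from 1 and returns at 9. It sets C6 by C–C instead of C–H bond formation.
- L‑proline aldol of 1 with commercial (E)‑4,4‑dimethoxybut‑2‑enal gives (4S)‑4‑[(1S,2E)‑1‑hydroxy‑4,4‑dimethoxybut‑2‑en‑1‑yl]‑2,2‑dimethyl‑1,3‑dioxan‑5‑one F1.
- TESOTf/2,6‑lutidine gives its TES ether F2.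
- PPTS in wet acetone unmasks the γ‑silyloxy enal F3.
- Diphenylprolinol silyl ether‑catalysed conjugate addition of nitromethane follows, using the catalyst enantiomer matched with the known syn preference of γ‑oxygenated acceptors. It gives the γ‑nitro aldehyde (3S)‑3‑substituted 4‑nitrobutanal F4.
- Wittig reaction with 7 gives the nitro enoate F5.
- A buffered TiCl3 Nef reaction converts CH2NO2 into the C1 aldehyde, which is 9.

**Step 1.** The electron‑rich heteroaryl aldehyde may give low conversion or an eroded anti:syn ratio. The fallback sets out from 1 and 2 and returns at 3.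
- A Cy2BCl/Et3N anti‑selective boron aldol gives the racemic anti adduct, that is 3 together with its enantiomer (4R)‑4‑[(R)‑furan‑3‑yl(hydroxy)methyl]‑2,2‑dimethyl‑1,3‑dioxan‑5‑one F6.
- Acylative kinetic resolution with a chiral isothiourea catalyst and Ac2O follows. It converts F6 into the acetate (R)‑[(4R)‑2,2‑dimethyl‑5‑oxo‑1,3‑dioxan‑4‑yl](furan‑3‑yl)methyl acetate F7 and leaves 3.

**Step 6.** The β,β‑disubstituted enone may iodinate slowly. The fallback sets out from 11, which is isolated this time, and returns at 17. The halogen is installed before ring closure.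
- K2CO3/NBS gives the α‑bromo‑β‑ketophosphonate F8.
- K2CO3/18‑crown‑6 closes it by HWE to the α‑bromoenone F9.
- F9 is coupled with 16 under the Stille conditions of step 9 to give 17.

**Further compounds**
F1 | step 4 | (4S)‑4‑[(1S,2E)‑1‑hydroxy‑4,4‑dimethoxybut‑2‑en‑1‑yl]‑2,2‑dimethyl‑1,3‑dioxan‑5‑one | O=C1COC(C)(C)O[C@H]1[C@@H](O)/C=C/C(OC)OC
F2 | step 4 | TES ether of F1 | O=C1COC(C)(C)O[C@H]1[C@@H](O[Si](CC)(CC)CC)/C=C/C(OC)OC
F3 | step 4 | (2E,4S)‑4‑[(4S)‑2,2‑dimethyl‑5‑oxo‑1,3‑dioxan‑4‑yl]‑4‑(triethylsilyloxy)but‑2‑enal | O=C1COC(C)(C)O[C@H]1[C@@H](O[Si](CC)(CC)CC)/C=C/C=O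
F4 | step 4 | (3S)‑3‑{(S)‑[(4S)‑2,2‑dimethyl‑5‑oxo‑1,3‑dioxan‑4‑yl](triethylsilyloxy)methyl}‑4‑nitrobutanal | O=CC[C@@H](C[N+](=O)[O-])[C@H](O[Si](CC)(CC)CC)[C@@H]1OC(C)(C)OCC1=O
F5 | step 4 | tert‑butyl (2E,5S)‑5‑(nitromethyl) analogue of 9 | C/C(=C\C[C@@H](C[N+](=O)[O-])[C@H](O[Si](CC)(CC)CC)[C@@H]1OC(C)(C)OCC1=O)C(=O)OC(C)(C)C
F6 | step 1 | (4R)‑4‑[(R)‑furan‑3‑yl(hydroxy)methyl]‑2,2‑dimethyl‑1,3‑dioxan‑5‑one | O=C1COC(C)(C)O[C@@H]1[C@H](O)c1ccoc1
F7 | step 1 | (R)‑[(4R)‑2,2‑dimethyl‑5‑oxo‑1,3‑dioxan‑4‑yl](furan‑3‑yl)methyl acetate | O=C1COC(C)(C)O[C@@H]1[C@H](OC(C)=O)c1ccoc1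
F8 | step 6 | α‑bromo derivative of 11 (C2 epimers) | C/C(=C\C[C@@H](C(=O)C(Br)P(=O)(OC)OC)[C@H](O[Si](CC)(CC)CC)[C@@H]1OC(C)(C)OCC1=O)C(=O)OC(C)(C)C
F9 | step 6 | α‑bromoenone (5‑bromo analogue of 13) | C/C(=C\C[C@H]1C(=O)C(Br)=C2COC(C)(C)O[C@H]2[C@H]1O[Si](CC)(CC)CC)C(=O)OC(C)(C)C
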